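## Retrosynthetic overview

1. The quinone ring is cut at both C(OMe)–C(=O) bonds, giving two (E)-2-(indol-3-yl)-3-methoxyacrylate esters that are joined head to tail.
2. Each of these bonds is made from a lithiated enol-ether carbon (a masked formyl carbon acting as an acyl-anion equivalent) and the ester carbonyl of the other half. The ring arrives with both methyl ethers in place and at the quinone oxidation level.
3. Each β-methoxyacrylate comes from an indol-3-ylacetate by Claisen formylation and O-methylation.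
4. The 7-prenylindol-3-ylacetate comes from 7-bromoindole by copper-carbenoid C3–H alkylation, then Stille prenylation; the other acetate is bought.
5. Ring order: both indole rings are bought; the quinone ring is the only ring formed, in the last step.

Assumption: the target has no stereocentre and no stereogenic double bond, so the SMILES defines it completely; the only geometry to control is the E configuration of the two acrylate intermediates.

Abbreviation: LiTMP = lithium 2,2,6,6-tetramethylpiperidide (LiNC9H18), used as its solution in THF.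

## Route

Step 1
Reactants: 1 methyl 2-(1H-indol-3-yl)acetate
Product: 3 methyl (E)-2-(1H-indol-3-yl)-3-methoxyprop-2-enoate, via sodium enolate 2 (not isolated)
Conditions: NaH (2.1 equiv), HCO2Me (5 equiv), DMF, 0 °C to rt; AcOH (1.1 equiv); Me2SO4 (1.3 equiv), rt
Reagents that add atoms: methyl formate, COC=O; dimethyl sulfate, COS(=O)(=O)OC
Why: Claisen formylation of the arylacetate followed by O-methylation of the formyl-ester enolate (the standard β-methoxyacrylate protocol); acetic acid reprotonates the indolide so that only the enolate oxygen is methylated, and the E isomer (OMe trans to the ester) is the thermodynamic product.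

Step 2
Reactants: 4 7-bromo-1H-indole
Product: 5 ethyl 2-(7-bromo-1H-indol-3-yl)acetate
Conditions: N2CHCO2Et (1.2 equiv, slow addition), Cu(OTf)2 (5 mol%), CH2Cl2, rt
Reagents that add atoms: ethyl diazoacetate, CCOC(=O)C=[N+]=[N-]
Why: Copper-carbenoid C–H functionalisation, in which the electrophilic copper carbene is attacked by C3 of the unprotected indole and a proton shift re-aromatises to the indol-3-ylacetate; the aryl bromide is inert.

Step 3
Reactants: 5 ethyl 2-(7-bromo-1H-indol-3-yl)acetate
Product: 6 ethyl 2-[7-(3-methylbut-2-en-1-yl)-1H-indol-3-yl]acetate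
Conditions: Bu3SnCH2CH=CMe2 (1.3 equiv), Pd(PPh3)4 (5 mol%), DMF, 100 °C
Reagents that add atoms: tributyl(3-methylbut-2-en-1-yl)stannane, CCCC[Sn](CCCC)(CCCC)CC=C(C)C
Why: Stille coupling under neutral conditions that tolerate the free N–H and the ester; reductive elimination from the π-prenyl palladium intermediate at its less hindered terminus gives the linear prenyl group.

Step 4
Reactants: 6 ethyl 2-[7-(3-methylbut-2-en-1-yl)-1H-indol-3-yl]acetate
Product: 8 ethyl (E)-3-methoxy-2-[7-(3-methylbut-2-en-1-yl)-1H-indol-3-yl]prop-2-enoate, via sodium enolate 7 (not isolated)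
Conditions: NaH (2.1 equiv), HCO2Et (5 equiv), DMF, 0 °C to rt; AcOH (1.1 equiv); Me2SO4 (1.3 equiv), rt
Reagents that add atoms: ethyl formate, CCOC=O; dimethyl sulfate, COS(=O)(=O)OC
Why: Same Claisen formylation and O-methylation as in step 1, with ethyl formate matched to the ethyl ester to avoid ester scrambling; the prenyl alkene is inert to these conditions and the E isomer is again the thermodynamic product.

Step 5
Reactants: 8 ethyl (E)-3-methoxy-2-[7-(3-methylbut-2-en-1-yl)-1H-indol-3-yl]prop-2-enoate; 3 methyl (E)-2-(1H-indol-3-yl)-3-methoxyprop-2-enoate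
Product: 14 2-(1H-indol-3-yl)-3,6-dimethoxy-5-[7-(3-methylbut-2-en-1-yl)-1H-indol-3-yl]cyclohexa-2,5-diene-1,4-dione, via C,N-dilithio acrylate 9 (not isolated), via N-lithio acrylate 10 (not isolated), via dilithio keto ester 11 (not isolated), via trilithio keto ester 12 (not isolated), via dilithio quinone 13 (not isolated)
Conditions: 8, LiTMP (2.1 equiv), THF, −95 °C; add 3 (1.1 equiv) pre-treated with LiTMP (1.0 equiv, THF, −78 °C); −95 to −60 °C; LiTMP (1.3 equiv), −78 to −30 °C; AcOH (5 equiv), −78 °C
Reagents that add atoms: none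
Why: Proposed new method: a head-to-tail acylative cyclodimerisation of two β-methoxyacrylates, in which ester-chelated lithiation of the enol-ether carbon of 8 (closest known reaction: β-lithiation of α-substituted β-alkoxyacrylates and their trapping by carbonyl compounds to give tetronates) lets this masked formyl carbon attack the ester carbonyl of 10 in a Claisen-type addition–elimination, after which a second, ketone-directed vinylic lithiation (analogy: C2 lithiation of chromones by LiTMP) closes the ring by a 6-exo Dieckmann-type acylation on the remaining ester; both E geometries place each lithiated carbon cis to the carbonyl it must reach, the N–H groups are masked as N–Li, and the quinone forms at its final oxidation level with no stereocentre created.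

## Compound list

1 | methyl 2-(1H-indol-3-yl)acetate | COC(=O)Cc1c[nH]c2ccccc12 | starting material
2 | sodium 2-(1H-indol-3-yl)-3-methoxy-3-oxoprop-1-en-1-olate (delocalised enolate, geometry not fixed) | [Na+].[O-]C=C(C(=O)OC)c1c[nH]c2ccccc12 | intermediate
3 | methyl (E)-2-(1H-indol-3-yl)-3-methoxyprop-2-enoate | CO/C=C(/C(=O)OC)c1c[nH]c2ccccc12 | intermediate
4 | 7-bromo-1H-indole | Brc1cccc2cc[nH]c12 | starting material
5 | ethyl 2-(7-bromo-1H-indol-3-yl)acetate | CCOC(=O)Cc1c[nH]c2c(Br)cccc12 | intermediate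
6 | ethyl 2-[7-(3-methylbut-2-en-1-yl)-1H-indol-3-yl]acetate | CCOC(=O)Cc1c[nH]c2c(CC=C(C)C)cccc12 | intermediate
7 | sodium 3-ethoxy-2-[7-(3-methylbut-2-en-1-yl)-1H-indol-3-yl]-3-oxoprop-1-en-1-olate (delocalised enolate, geometry not fixed) | [Na+].[O-]C=C(C(=O)OCC)c1c[nH]c2c(CC=C(C)C)cccc12 | intermediate
8 | ethyl (E)-3-methoxy-2-[7-(3-methylbut-2-en-1-yl)-1H-indol-3-yl]prop-2-enoate | CO/C=C(/C(=O)OCC)c1c[nH]c2c(CC=C(C)C)cccc12 | intermediate
9 | ethyl (E)-3-lithio-2-[1-lithio-7-(3-methylbut-2-en-1-yl)indol-3-yl]-3-methoxyprop-2-enoate | CO/C([Li])=C(/C(=O)OCC)c1cn([Li])c2c(CC=C(C)C)cccc12 | intermediate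
10 | methyl (E)-2-(1-lithioindol-3-yl)-3-methoxyprop-2-enoate | CO/C=C(/C(=O)OC)c1cn([Li])c2ccccc12 | intermediate
11 | ethyl (2E,5E)-5-(1-lithioindol-3-yl)-2-[1-lithio-7-(3-methylbut-2-en-1-yl)indol-3-yl]-3,6-dimethoxy-4-oxohexa-2,5-dienoate | CO/C=C(/C(=O)C(/OC)=C(\C(=O)OCC)c1cn([Li])c2c(CC=C(C)C)cccc12)c1cn([Li])c2ccccc12 | intermediate
12 | ethyl (2E,5E)-6-lithio-5-(1-lithioindol-3-yl)-2-[1-lithio-7-(3-methylbut-2-en-1-yl)indol-3-yl]-3,6-dimethoxy-4-oxohexa-2,5-dienoate | CO/C([Li])=C(/C(=O)C(/OC)=C(\C(=O)OCC)c1cn([Li])c2c(CC=C(C)C)cccc12)c1cn([Li])c2ccccc12 | intermediate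
13 | 2-(1-lithioindol-3-yl)-5-[1-lithio-7-(3-methylbut-2-en-1-yl)indol-3-yl]-3,6-dimethoxycyclohexa-2,5-diene-1,4-dione | COC1=C(c2cn([Li])c3ccccc23)C(=O)C(OC)=C(c2cn([Li])c3c(CC=C(C)C)cccc23)C1=O | intermediate
14 | 2-(1H-indol-3-yl)-3,6-dimethoxy-5-[7-(3-methylbut-2-en-1-yl)-1H-indol-3-yl]cyclohexa-2,5-diene-1,4-dione | COC1=C(c2c[nH]c3ccccc23)C(=O)C(OC)=C(c2c[nH]c3c(CC=C(C)C)cccc23)C1=O | target

## Step count and risks

Total steps: 5. Longest linear sequence: 4 steps (4 → 5 → 6 → 8 → 14).

Steps most likely to fail: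

**Step 5 (ring-forming double acylation).** This step is untested chemistry. The risks are attack of the vinyllithium at the enol-ether carbon of the partner instead of its ester, double addition to the new ketone, incomplete second lithiation, and lithium scrambling that would give the two symmetrical quinones beside 14.

Fallback: it sets out from 3 and 8 and comes back at 14, using a silyl-protected mono-anion, reversed roles of the partners and an isolated open-chain intermediate.
- 3 is N-silylated (NaH, i-Pr3SiCl, THF, 0 °C) to methyl (E)-3-methoxy-2-[1-(triisopropylsilyl)-1H-indol-3-yl]prop-2-enoate F1; the silyl group removes the acidic N–H and shields C2.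
- LiTMP (1.05 equiv, THF, −95 °C) converts F1 into methyl (E)-3-lithio-3-methoxy-2-[1-(triisopropylsilyl)-1H-indol-3-yl]prop-2-enoate F2.
- F2 is added by cannula to an excess of ethyl (E)-2-[1-lithio-7-(3-methylbut-2-en-1-yl)indol-3-yl]-3-methoxyprop-2-enoate F3, made from 8 and LiTMP (1.0 equiv).
- A cold AcOH quench lets the open keto ester methyl (2E,5E)-3,6-dimethoxy-5-[7-(3-methylbut-2-en-1-yl)-1H-indol-3-yl]-4-oxo-2-[1-(triisopropylsilyl)-1H-indol-3-yl]hexa-2,5-dienoate F4 be isolated and purified.
- In a separate operation LiTMP (2.2 equiv, THF, −78 to −30 °C) closes F4 to 3,6-dimethoxy-2-[7-(3-methylbut-2-en-1-yl)-1H-indol-3-yl]-5-[1-(triisopropylsilyl)-1H-indol-3-yl]cyclohexa-2,5-diene-1,4-dione F5.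
- Bu4NF buffered with AcOH (THF, 0 °C) removes the silyl group to give 14.

**Step 3 (Stille prenylation).** The risks are formation of the branched (1,1-dimethylallyl) isomer and sluggish coupling next to the free N–H.

Fallback: it sets out from 5 and comes back at 6. The prenyl group is built in two stages instead of being transferred whole. Suzuki–Miyaura coupling of 5 with allylboronic acid pinacol ester (PdCl2(dppf), CsF, THF, 65 °C) gives ethyl 2-[7-(prop-2-en-1-yl)-1H-indol-3-yl]acetate F6, for which no regiochemical ambiguity exists. Olefin cross-metathesis with 2-methylbut-2-ene (second-generation Grubbs catalyst, RuCl2(=CHPh)(PCy3)(H2IMes), CH2Cl2, 40 °C) then turns the allyl group into the prenyl group of 6.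

**Step 2 (carbenoid C3–H alkylation).** The risks are competing N–H insertion, C2 alkylation or double alkylation on the unprotected indole.

Fallback: it sets out from 4 and comes back at 5. Uncatalysed C3 acylation with oxalyl chloride (Et2O, 0 °C), then EtOH, gives ethyl 2-(7-bromo-1H-indol-3-yl)-2-oxoacetate F7 with reliable C3 selectivity. Ionic hydrogenation of the aryl ketone (Et3SiH, CF3CO2H, rt) reduces it to the methylene group of 5.

## Further compounds

F1 | step 5 | methyl (E)-3-methoxy-2-[1-(triisopropylsilyl)-1H-indol-3-yl]prop-2-enoate | CO/C=C(/C(=O)OC)c1cn([Si](C(C)C)(C(C)C)C(C)C)c2ccccc12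
F2 | step 5 | methyl (E)-3-lithio-3-methoxy-2-[1-(triisopropylsilyl)-1H-indol-3-yl]prop-2-enoate | CO/C([Li])=C(/C(=O)OC)c1cn([Si](C(C)C)(C(C)C)C(C)C)c2ccccc12
F3 | step 5 | ethyl (E)-2-[1-lithio-7-(3-methylbut-2-en-1-yl)indol-3-yl]-3-methoxyprop-2-enoate | CO/C=C(/C(=O)OCC)c1cn([Li])c2c(CC=C(C)C)cccc12
F4 | step 5 | methyl (2E,5E)-3,6-dimethoxy-5-[7-(3-methylbut-2-en-1-yl)-1H-indol-3-yl]-4-oxo-2-[1-(triisopropylsilyl)-1H-indol-3-yl]hexa-2,5-dienoate | CO/C=C(/C(=O)C(/OC)=C(\C(=O)OC)c1cn([Si](C(C)C)(C(C)C)C(C)C)c2ccccc12)c1c[nH]c2c(CC=C(C)C)cccc12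
F5 | step 5 | 3,6-dimethoxy-2-[7-(3-methylbut-2-en-1-yl)-1H-indol-3-yl]-5-[1-(triisopropylsilyl)-1H-indol-3-yl]cyclohexa-2,5-diene-1,4-dione | COC1=C(c2cn([Si](C(C)C)(C(C)C)C(C)C)c3ccccc23)C(=O)C(OC)=C(c2c[nH]c3c(CC=C(C)C)cccc23)C1=O
F6 | step 3 | ethyl 2-[7-(prop-2-en-1-yl)-1H-indol-3-yl]acetate | CCOC(=O)Cc1c[nH]c2c(CC=C)cccc12
F7 | step 2 | ethyl 2-(7-bromo-1H-indol-3-yl)-2-oxoacetate | CCOC(=O)C(=O)c1c[nH]c2c(Br)cccc12
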